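**Plan**
- Retrosynthesis: CO2H comes from CH2OSi. The O1–C6 bond (with C5–H) is cut by a retro iodo-cyclisation to a (Z)-homoallylic hydroperoxide. C3–OOH comes from C3–OMs with inversion. Last, C3–C4 and C5–C6 are cut together.
- Enabling feature: in the 1,2-dioxane ring the unsubstituted C4H2–C5H2 bridge joins the two peroxy carbons C3 and C6. C6–C5–C4 can therefore be an allylboron unit built from vinyl–B(pin), and C3 can be an aldehyde carbon.
- Forward order: a C18 carbinyl benzoate, the vinylboronate and a C4 aldehyde are joined in one flask. O–O is then brought in at C3, and the only ring is closed at C6 (6-endo). The helpers (I, Si) leave, and CH2OH becomes CO2H.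
- Stereochemistry: the side-chain methyl centre is bought and the C18 carbinol is set by an enzyme. That centre is relayed through C6–B to C3 and to the Z geometry of C5=C6. C3 is then inverted by HOO−, and Z geometry plus C3 regenerate C6 in the anti ring closure.

Key step: step 5

Assumption: farnesylacetone is used as the geometrically pure (5E,9E) isomer.

Step 1
Reactants: 1 methyl (R)-3-hydroxy-2-methylpropanoate
Product: 2 methyl (R)-3-[(tert-butyldimethylsilyl)oxy]-2-methylpropanoate
Conditions: TBSCl, imidazole, CH2Cl2, 0 °C to rt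
Reagents that add atoms: tert-butyldimethylsilyl chloride, CC(C)(C)[Si](C)(C)Cl
Why: Routine silylation of the primary alcohol, which leaves the purchased stereocentre (the future C2 of the acid) untouched.

Step 2
Reactants: 2 methyl (R)-3-[(tert-butyldimethylsilyl)oxy]-2-methylpropanoate
Product: 3 (R)-3-[(tert-butyldimethylsilyl)oxy]-2-methylpropanal
Conditions: DIBAL-H (1.05 equiv), CH2Cl2, −78 °C; aq. tartrate work-up
Reagents that add atoms: none
Why: Partial ester reduction stops at the tetrahedral aluminate at −78 °C, and the cold, non-basic work-up should keep the α-stereocentre intact.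

Step 3
Reactants: 4 (5E,9E)-6,10,14-trimethylpentadeca-5,9,13-trien-2-one (farnesylacetone)
Product: 5 (2R,5E,9E)-6,10,14-trimethylpentadeca-5,9,13-trien-2-ol
Conditions: (R)-selective alcohol dehydrogenase (Lactobacillus type), NADP+ (cat.), i-PrOH, pH 7 buffer/MTBE, 30 °C
Reagents that add atoms: none
Why: Anti-Prelog biocatalytic ketone reduction tells methyl from the long chain far better than hydride reagents, sets the (R)-carbinol and leaves the alkenes alone.

Step 4
Reactants: 5 (2R,5E,9E)-6,10,14-trimethylpentadeca-5,9,13-trien-2-ol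
Product: 6 (2R,5E,9E)-6,10,14-trimethylpentadeca-5,9,13-trien-2-yl 2,4,6-triisopropylbenzoate
Conditions: 2,4,6-triisopropylbenzoyl chloride, Et3N, DMAP (cat.), CH2Cl2, reflux
Reagents that add atoms: 2,4,6-triisopropylbenzoyl chloride, CC(C)c1cc(C(C)C)c(C(=O)Cl)c(C(C)C)c1
Why: O-Acylation proceeds with retention and installs a hindered benzoate that directs the α-lithiation, resists nucleophilic attack and later serves as the leaving group.

Step 5
Reactants: 6 (2R,5E,9E)-6,10,14-trimethylpentadeca-5,9,13-trien-2-yl 2,4,6-triisopropylbenzoate; 7 vinylboronic acid pinacol ester; 3 (R)-3-[(tert-butyldimethylsilyl)oxy]-2-methylpropanal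
Product: 12 (2R,3R,5Z,9E,13E)-1-[(tert-butyldimethylsilyl)oxy]-2,6,10,14,18-pentamethylnonadeca-5,9,13,17-tetraen-3-ol, via lithiated benzoate 8 (not isolated), via vinylboronate complex 9 (not isolated), via tertiary allylboronate 10 (not isolated), via borate ester 11 (not isolated)
Conditions: s-BuLi, TMEDA, CPME, −60 °C; 7, −60 to 40 °C; volatiles off, toluene; 3, 0 °C to rt; aq. NH4Cl
Reagents that add atoms: none
Why: Carbonyl-directed α-deprotonation of 6 gives configurationally stable 8 with retention, borylation with retention gives 9, and on warming the vinyl group shifts from boron to C6 anti to the departing benzoate (1,2-metallate rearrangement, inversion at C6), which forms C5–C6 and gives (S)-10. Aldehyde 3 then reacts with 10 through a closed six-membered chair (Zimmerman–Traxler) transition state with allylic transposition, which forms C3–C4 and moves the double bond to C5=C6, and hydrolysis of borate 11 releases 12. The closest known reaction types are the lithiation–borylation of secondary alkyl 2,4,6-triisopropylbenzoates and the in situ allylboration of aldehydes with α,α-disubstituted allyl pinacolboronates. No ring of the target is closed here, because the step is a three-component chain assembly in which vinyl–B(pin) acts as an ethane-1,2-diyl linchpin. C3 (R) is controlled by chirality transfer from the C6–B centre with the aldehyde residue equatorial, reinforced by the Felkin–Anh preference of 3 (2,3-syn), and the Z geometry is controlled by the pinacol methyl groups, which push the long chain into the pseudo-axial site and the methyl group into the pseudo-equatorial site. The step needs α-lithiation rather than allylic metalation, secured by the directing carbonyl group, the low temperature and the blocked ortho positions, and it needs γ-selective allyl transfer, secured by the cyclic transition state.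

Step 6
Reactants: 12 (2R,3R,5Z,9E,13E)-1-[(tert-butyldimethylsilyl)oxy]-2,6,10,14,18-pentamethylnonadeca-5,9,13,17-tetraen-3-ol
Product: 13 (2R,3R,5Z,9E,13E)-1-[(tert-butyldimethylsilyl)oxy]-2,6,10,14,18-pentamethylnonadeca-5,9,13,17-tetraen-3-yl methanesulfonate
Conditions: MsCl, Et3N, CH2Cl2, 0 °C
Reagents that add atoms: methanesulfonyl chloride, CS(=O)(=O)Cl
Why: Sulfonylation at oxygen activates C3 without touching its configuration.

Step 7
Reactants: 13 (2R,3R,5Z,9E,13E)-1-[(tert-butyldimethylsilyl)oxy]-2,6,10,14,18-pentamethylnonadeca-5,9,13,17-tetraen-3-yl methanesulfonate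
Product: 14 tert-butyl{[(2R,3S,5Z,9E,13E)-3-hydroperoxy-2,6,10,14,18-pentamethylnonadeca-5,9,13,17-tetraen-1-yl]oxy}dimethylsilane
Conditions: 50% aq. H2O2 (excess), KOH, MeOH/THF, 0 °C to rt
Reagents that add atoms: hydrogen peroxide, OO
Why: SN2 displacement of a secondary sulfonate by the α-effect nucleophile HOO− brings in both peroxide oxygens and inverts C3 to the (S) configuration of the target.

Step 8
Reactants: 14 tert-butyl{[(2R,3S,5Z,9E,13E)-3-hydroperoxy-2,6,10,14,18-pentamethylnonadeca-5,9,13,17-tetraen-1-yl]oxy}dimethylsilane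
Product: 15 tert-butyl{(2R)-2-[(3S,5S,6S)-5-iodo-6-methyl-6-[(3E,7E)-4,8,12-trimethyltrideca-3,7,11-trien-1-yl]-1,2-dioxan-3-yl]propoxy}dimethylsilane
Conditions: NIS (1.05 equiv), CH2Cl2, dark, 0 °C
Reagents that add atoms: N-iodosuccinimide, O=C1CCC(=O)N1I
Why: In this electrophile-induced cyclisation of an unsaturated hydroperoxide (cycloperoxyiodination), iodonium formation is reversible and only C5=C6 has an internal nucleophile, so the terminal peroxy oxygen opens it anti at tertiary C6 (6-endo, Markovnikov) through a chair with the C3 side chain equatorial, and the Z geometry places the long chain axial and cis to that side chain, which sets (6S).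

Step 9
Reactants: 15 tert-butyl{(2R)-2-[(3S,5S,6S)-5-iodo-6-methyl-6-[(3E,7E)-4,8,12-trimethyltrideca-3,7,11-trien-1-yl]-1,2-dioxan-3-yl]propoxy}dimethylsilane
Product: 16 tert-butyl{(2R)-2-[(3S,6S)-6-methyl-6-[(3E,7E)-4,8,12-trimethyltrideca-3,7,11-trien-1-yl]-1,2-dioxan-3-yl]propoxy}dimethylsilane
Conditions: Bu3SnH (1.5 equiv), PhSeSePh (20 mol%), Et3B/air (cat.), toluene, 0 °C to rt
Reagents that add atoms: none
Why: In this radical-chain deiodination, benzeneselenol formed in situ should transfer hydrogen to the C5 radical faster than that radical can add 5-exo to the nearest side-chain double bond or attack the O–O bond.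

Step 10
Reactants: 16 tert-butyl{(2R)-2-[(3S,6S)-6-methyl-6-[(3E,7E)-4,8,12-trimethyltrideca-3,7,11-trien-1-yl]-1,2-dioxan-3-yl]propoxy}dimethylsilane
Product: 17 (2R)-2-[(3S,6S)-6-methyl-6-[(3E,7E)-4,8,12-trimethyltrideca-3,7,11-trien-1-yl]-1,2-dioxan-3-yl]propan-1-ol
Conditions: HF·pyridine, pyridine/THF, 0 °C to rt
Reagents that add atoms: none
Why: Fluoride-driven desilylation under buffered, non-basic conditions avoids base-induced (Kornblum–DeLaMare type) cleavage of the dioxane.

Step 11
Reactants: 17 (2R)-2-[(3S,6S)-6-methyl-6-[(3E,7E)-4,8,12-trimethyltrideca-3,7,11-trien-1-yl]-1,2-dioxan-3-yl]propan-1-ol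
Product: 19 (2S)-2-[(3S,6S)-6-methyl-6-[(3E,7E)-4,8,12-trimethyltrideca-3,7,11-trien-1-yl]-1,2-dioxan-3-yl]propanoic acid, via aldehyde 18 (not isolated)
Conditions: TEMPO (20 mol%), PhI(OAc)2 (2.2 equiv), MeCN/H2O, 0 °C to rt
Reagents that add atoms: water, O
Why: Oxoammonium oxidation takes the alcohol through aldehyde 18 and its hydrate to the acid under weakly acidic conditions that spare the trisubstituted alkenes, the O–O bond and the α-stereocentre.

**Compound list**
1 | methyl (R)-3-hydroxy-2-methylpropanoate | COC(=O)[C@H](C)CO | starting material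
2 | methyl (R)-3-[(tert-butyldimethylsilyl)oxy]-2-methylpropanoate | COC(=O)[C@H](C)CO[Si](C)(C)C(C)(C)C | intermediate
3 | (R)-3-[(tert-butyldimethylsilyl)oxy]-2-methylpropanal | O=C[C@H](C)CO[Si](C)(C)C(C)(C)C | intermediate
4 | (5E,9E)-farnesylacetone | CC(C)=CCC/C(C)=C/CC/C(C)=C/CCC(C)=O | starting material
5 | (2R,5E,9E)-6,10,14-trimethylpentadeca-5,9,13-trien-2-ol | CC(C)=CCC/C(C)=C/CC/C(C)=C/CC[C@@H](C)O | intermediate
6 | (2R)-carbinyl 2,4,6-triisopropylbenzoate of 5 | CC(C)=CCC/C(C)=C/CC/C(C)=C/CC[C@@H](C)OC(=O)c1c(C(C)C)cc(C(C)C)cc1C(C)C | intermediate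
7 | vinylboronic acid pinacol ester | C=CB1OC(C)(C)C(C)(C)O1 | starting material
8 | α-lithiated benzoate (Li in place of the carbinyl H, retention) | CC(C)=CCC/C(C)=C/CC/C(C)=C/CC[C@@]([Li])(C)OC(=O)c1c(C(C)C)cc(C(C)C)cc1C(C)C | intermediate
9 | lithium vinylboronate complex | CC(C)=CCC/C(C)=C/CC/C(C)=C/CC[C@@]([B-]1(C=C)OC(C)(C)C(C)(C)O1)(C)OC(=O)c1c(C(C)C)cc(C(C)C)cc1C(C)C.[Li+] | intermediate
10 | 2-[(3S,6E,10E)-3,7,11,15-tetramethylhexadeca-1,6,10,14-tetraen-3-yl]-4,4,5,5-tetramethyl-1,3,2-dioxaborolane | CC(C)=CCC/C(C)=C/CC/C(C)=C/CC[C@](B1OC(C)(C)C(C)(C)O1)(C)C=C | intermediate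
11 | pinacol borate ester of 12 | CC(C)=CCC/C(C)=C/CC/C(C)=C/CC/C(C)=C\C[C@@H](OB1OC(C)(C)C(C)(C)O1)[C@H](C)CO[Si](C)(C)C(C)(C)C | intermediate
12 | (2R,3R,5Z,9E,13E)-homoallylic alcohol | CC(C)=CCC/C(C)=C/CC/C(C)=C/CC/C(C)=C\C[C@@H](O)[C@H](C)CO[Si](C)(C)C(C)(C)C | intermediate
13 | (2R,3R,5Z,9E,13E)-methanesulfonate | CC(C)=CCC/C(C)=C/CC/C(C)=C/CC/C(C)=C\C[C@@H](OS(C)(=O)=O)[C@H](C)CO[Si](C)(C)C(C)(C)C | intermediate
14 | (2R,3S,5Z,9E,13E)-hydroperoxide | CC(C)=CCC/C(C)=C/CC/C(C)=C/CC/C(C)=C\C[C@H](OO)[C@H](C)CO[Si](C)(C)C(C)(C)C | intermediate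
15 | (3S,5S,6S)-5-iodo-1,2-dioxane silyl ether | CC(C)=CCC/C(C)=C/CC/C(C)=C/CC[C@@]1(C)[C@@H](I)C[C@@H]([C@H](C)CO[Si](C)(C)C(C)(C)C)OO1 | intermediate
16 | (3S,6S)-1,2-dioxane silyl ether | CC(C)=CCC/C(C)=C/CC/C(C)=C/CC[C@@]1(C)CC[C@@H]([C@H](C)CO[Si](C)(C)C(C)(C)C)OO1 | intermediate
17 | (2R)-2-[(3S,6S)-dioxanyl]propan-1-ol | CC(C)=CCC/C(C)=C/CC/C(C)=C/CC[C@@]1(C)CC[C@@H]([C@H](C)CO)OO1 | intermediate
18 | (2S)-2-[(3S,6S)-dioxanyl]propanal | CC(C)=CCC/C(C)=C/CC/C(C)=C/CC[C@@]1(C)CC[C@@H]([C@H](C)C=O)OO1 | intermediate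
19 | CNP0179915.1, (2S)-2-[(3S,6S)-dioxanyl]propanoic acid | CC(C)=CCC/C(C)=C/CC/C(C)=C/CC[C@@]1(C)CC[C@@H]([C@H](C)C(=O)O)OO1 | target

Total step count: 11. Longest linear sequence: 9 steps (4 to 19, steps 3–11).

**Steps most likely to fail**

1. Step 5.
   - What may go wrong: allylic metalation of the polyene may compete. Reversible boronate formation may erode stereochemical fidelity. Aldehyde 3 may epimerise in the basic flask. Discrimination between the pseudo-axial and pseudo-equatorial sites may be too weak.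
   - Fallback: it sets out from aldehyde 3, with commercial (2E,6E,10E)-geranylgeraniol as the C20 partner, and comes back at 12.
     - Geranylgeraniol is acylated with methyl chloroformate/pyridine to (2E,6E,10E)-geranylgeranyl methyl carbonate F1.
     - A chiral N-heterocyclic carbene–copper(I) catalysed SN2' borylation of F1 with bis(pinacolato)diboron gives the same allylboronate 10, now isolated under neutral conditions.
     - Purified 10 is stirred with 3 in toluene to give 12.

2. Step 7.
   - What may go wrong: substitution at the β-branched secondary carbon may be slow. E2 elimination, homoallylic participation of C5=C6 and silyl loss in hydroxide may compete.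
   - Fallback: it sets out from alcohol 12 and comes back at 14.
     - Alcohol 12 is converted at −78 °C (Tf2O, 2,6-lutidine) into the (3R)-trifluoromethanesulfonate F2.
     - F2 alkylates the potassium salt of 2-hydroperoxytetrahydropyran in THF at 0 °C with inversion, giving the (3S)-tetrahydropyranyl monoperoxyacetal F3.
     - Mild acid methanolysis (PPTS, MeOH) of F3 frees hydroperoxide 14.

3. Step 9.
   - What may go wrong: the C5 radical may be captured by the nearest side-chain double bond, or may attack the O–O bond, before hydrogen transfer. Selenyl radicals may cause E/Z drift of the chain.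
   - Fallback: it sets out from hydroperoxide 14, comes back at 16 and removes the helper without a carbon radical.
     - N-(Phenylseleno)phthalimide with catalytic camphorsulfonic acid (CH2Cl2, −78 to 0 °C) cyclises 14 by the same anti 6-endo mode to the 5-phenylselanyl dioxane F4.
     - mCPBA (1 equiv, −78 °C) gives the selenoxide F5.
     - On warming, F5 undergoes syn elimination towards C4 to give the 3,6-dihydro-1,2-dioxine F6.
     - Diimide (potassium azodicarboxylate, AcOH, 0 °C) is added in portions and stopped when the 1,2-disubstituted ring alkene is consumed, which gives 16.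
     - The margin of selectivity over the three trisubstituted chain alkenes is narrow, so the diimide dosage has to be watched closely.

**Further compounds**
F1 | step 5 | (2E,6E,10E)-geranylgeranyl methyl carbonate | CC(C)=CCC/C(C)=C/CC/C(C)=C/CC/C(C)=C/COC(=O)OC
F2 | step 7 | (2R,3R,5Z,9E,13E)-trifluoromethanesulfonate of 12 | CC(C)=CCC/C(C)=C/CC/C(C)=C/CC/C(C)=C\C[C@@H](OS(=O)(=O)C(F)(F)F)[C@H](C)CO[Si](C)(C)C(C)(C)C
F3 | step 7 | (2R,3S,5Z,9E,13E)-tetrahydropyran-2-yl monoperoxyacetal | CC(C)=CCC/C(C)=C/CC/C(C)=C/CC/C(C)=C\C[C@H](OOC1CCCCO1)[C@H](C)CO[Si](C)(C)C(C)(C)C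
F4 | step 9 | 5-phenylselanyl-1,2-dioxane silyl ether | CC(C)=CCC/C(C)=C/CC/C(C)=C/CC[C@@]1(C)[C@@H]([Se]c2ccccc2)C[C@@H]([C@H](C)CO[Si](C)(C)C(C)(C)C)OO1
F5 | step 9 | corresponding selenoxide | CC(C)=CCC/C(C)=C/CC/C(C)=C/CC[C@@]1(C)[C@@H]([Se](=O)c2ccccc2)C[C@@H]([C@H](C)CO[Si](C)(C)C(C)(C)C)OO1
F6 | step 9 | (3S,6S)-3,6-dihydro-1,2-dioxine silyl ether | CC(C)=CCC/C(C)=C/CC/C(C)=C/CC[C@@]1(C)C=C[C@@H]([C@H](C)CO[Si](C)(C)C(C)(C)C)OO1
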